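**Plan**

- Retrosynthesis: the benzyl group is taken off O7, then the four-oxygen aryl ring on C3 (ring B) is traced back to a 2,3-dimethoxy-1,4-benzoquinone. The C1'–C2' bond of that ring is cut, which reopens it to a squarate-derived cyclobutenone bearing an alkyne; the C5'–C6' bond is then cut between the alkyne and dimethyl squarate.
- Enabling feature: ring B has four contiguous oxygens on C2'–C5' and a single hydrogen on C6'. C3' and C4' with their methoxy groups are the squarate alkene carbons, C2' and C5' are the two quinone carbonyls, and C1' and C6' are the two alkyne carbons.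
- The alkyne carbons go back to the carboxyl carbon of a chroman-3-carboxylic acid and to CBr4. The pyran ring (ring C) is cut at O1–C2 and C3=C4 to a salicylaldehyde and acrolein.
- Forward order: ring A is purchased (2-methoxyresorcinol), ring C is closed by oxa-Michael/aldol annulation, and ring B is grown last by cyclobutenone ring expansion. Reductive methylation and debenzylation finish the synthesis.
- Stereochemistry: C3 is set once, by ligand-controlled asymmetric hydrogenation of the 2H-chromene-3-carboxylic acid. It is then carried through untouched; its descriptor alternates between R and S only because the substituent priorities change.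

Key step: step 10

Assumption: the sense of induction of the iridium catalyst in step 5 is assigned in a trial run and the ligand antipode giving (R)-8 is used. The carbinol carbon of 14 forms as both epimers, which is of no consequence because it becomes a quinone carbonyl.

**Route**

Step 1
Reactants: 1 2-methoxyresorcinol
Product: 3 2,4-dihydroxy-3-methoxybenzaldehyde, via iminium chloride 2 (not isolated)
Conditions: POCl3, DMF, MeCN, 0 °C to rt; then H2O, 50 °C
Reagents that add atoms: N,N-dimethylformamide CN(C)C=O; water O
Why: Vilsmeier–Haack formylation should occur at the only ring position activated by both hydroxyls (ortho to one, para to the other), and the aryl iminium salt is hydrolysed to the aldehyde on aqueous warming.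

Step 2
Reactants: 3 2,4-dihydroxy-3-methoxybenzaldehyde
Product: 4 4-(benzyloxy)-2-hydroxy-3-methoxybenzaldehyde
Conditions: BnBr (1.05 equiv), NaHCO3, KI (cat.), MeCN, 60 °C
Reagents that add atoms: benzyl bromide BrCc1ccccc1
Why: Williamson etherification with a weak base should select the more acidic 4-OH (para to the formyl group), while the 2-OH is held in a hydrogen bond to the aldehyde and stays free for ring C.

Step 3
Reactants: 4 4-(benzyloxy)-2-hydroxy-3-methoxybenzaldehyde; 5 acrolein
Product: 6 7-(benzyloxy)-8-methoxy-2H-chromene-3-carbaldehyde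
Conditions: K2CO3, 1,4-dioxane, reflux
Reagents that add atoms: none
Why: Oxa-Michael addition of the phenoxide to acrolein followed by intramolecular aldol condensation onto the aryl aldehyde (domino oxa-Michael/aldol annulation of salicylaldehydes) closes ring C as the conjugated enal.

Step 4
Reactants: 6 7-(benzyloxy)-8-methoxy-2H-chromene-3-carbaldehyde
Product: 7 7-(benzyloxy)-8-methoxy-2H-chromene-3-carboxylic acid
Conditions: NaClO2, NaH2PO4, 2-methyl-2-butene, t-BuOH/H2O, rt
Reagents that add atoms: sodium chlorite [Na+].[O-]Cl=O
Why: Pinnick oxidation converts the enal into the acid without touching the C3=C4 alkene, and the alkene scavenger removes hypochlorous acid before it can chlorinate the electron-rich ring A.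

Step 5
Reactants: 7 7-(benzyloxy)-8-methoxy-2H-chromene-3-carboxylic acid
Product: 8 (3R)-7-(benzyloxy)-8-methoxychroman-3-carboxylic acid
Conditions: [Ir(cod)(SIPHOX)]BArF (1 mol%), H2 (6 atm), Et3N (0.5 equiv), MeOH, rt
Reagents that add atoms: none
Why: Carboxylate-directed iridium-catalysed asymmetric hydrogenation is established for 2H-chromene-3-carboxylic acids with spiro phosphine–oxazoline ligands; the chiral ligand alone decides the face of hydrogen delivery to C3=C4 and so sets C3 (3R in the acid, the same spatial arrangement as 3S in the target), and the homogeneous catalyst leaves the benzyl ether alone.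

Step 6
Reactants: 8 (3R)-7-(benzyloxy)-8-methoxychroman-3-carboxylic acid
Product: 9 [(3S)-7-(benzyloxy)-8-methoxychroman-3-yl]methanol
Conditions: BH3·THF, THF, 0 °C to rt; aq. work-up
Reagents that add atoms: none
Why: Borane reduces the carboxylic acid chemoselectively to the primary alcohol via the acyloxyborane, with no reaction at C3 and no effect on the aryl and benzyl ethers.

Step 7
Reactants: 9 [(3S)-7-(benzyloxy)-8-methoxychroman-3-yl]methanol
Product: 10 (3R)-7-(benzyloxy)-8-methoxychroman-3-carbaldehyde
Conditions: Dess–Martin periodinane, NaHCO3, CH2Cl2, 0 °C; used crude at once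
Reagents that add atoms: none
Why: Dess–Martin oxidation under buffered, base-free conditions is the standard way to make α-branched β-alkoxy aldehydes without enolization, and immediate use keeps the C3 centre intact.

Step 8
Reactants: 10 (3R)-7-(benzyloxy)-8-methoxychroman-3-carbaldehyde
Product: 11 (3S)-7-(benzyloxy)-3-(2,2-dibromoethenyl)-8-methoxychroman
Conditions: CBr4, PPh3, Zn dust, CH2Cl2, rt (ylide preformed); then 10, 0 °C
Reagents that add atoms: carbon tetrabromide BrC(Br)(Br)Br
Why: Corey–Fuchs dibromoolefination is a Wittig-type reaction of the non-basic ylide Ph3P=CBr2, which is preformed with zinc so that no amine base meets the aldehyde, and it therefore converts the formyl group into the 1,1-dibromoalkene without deprotonating C3.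

Step 9
Reactants: 11 (3S)-7-(benzyloxy)-3-(2,2-dibromoethenyl)-8-methoxychroman; 12 dimethyl squarate
Product: 14 4-{[(3S)-7-(benzyloxy)-8-methoxychroman-3-yl]ethynyl}-4-hydroxy-2,3-dimethoxycyclobut-2-en-1-one (both carbinol epimers), via lithium acetylide 13 (not isolated)
Conditions: n-BuLi (2.0 equiv), THF, −78 °C; cannulated into 12, THF, −78 °C; sat. aq. NH4Cl, −78 °C
Reagents that add atoms: none
Why: In the second stage of the Corey–Fuchs sequence, bromine–lithium exchange, Fritsch–Buttenberg–Wiechell rearrangement and deprotonation give the lithium acetylide, which adds 1,2 to one carbonyl of dimethyl squarate as lithium acetylides are known to do, with inverse addition at low temperature preventing a second addition.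

Step 10
Reactants: 14 4-{[(3S)-7-(benzyloxy)-8-methoxychroman-3-yl]ethynyl}-4-hydroxy-2,3-dimethoxycyclobut-2-en-1-one
Product: 16 5-[(3S)-7-(benzyloxy)-8-methoxychroman-3-yl]-2,3-dimethoxy-1,4-benzoquinone, via enynylketene 15 (not isolated)
Conditions: p-xylene (0.01 M, degassed), 138 °C, 30 min
Reagents that add atoms: none
Why: Thermal conrotatory 4π-electrocyclic opening of the cyclobutenone, with the hydroxyl rotating outward, should give the (Z)-enynylketene 15 in which alkyne and ketene are cis. The ketene carbon then bonds to the distal alkyne carbon, the one bearing the chroman, so that ring B closes as a six-membered ring through a transient σ,π-diradical (Moore cyclization of an ene-yne-ketene, related to the Myers–Saito cycloaromatization), and transfer of the hydroxyl hydrogen to the ring carbon radical gives the quinone; the whole is the Moore rearrangement of 4-alkynyl-4-hydroxycyclobutenones. No stereocentre is created, the carbinol centre of 14 is destroyed so both epimers converge, and C3 of the chroman lies outside the reacting π system under neutral conditions and keeps its configuration. The step needs six-membered closure rather than five-membered closure to an alkylidenecyclopentenedione, and hydroxyl-hydrogen transfer rather than abstraction of a C2–H or C4–H of the chroman by the ring radical. The saturated C3 substituent on the alkyne offers no stabilization to the exocyclic vinyl radical of the five-ring path, the free OH is placed to deliver its hydrogen quickly, and high dilution suppresses intermolecular radical reactions.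

Step 11
Reactants: 16 5-[(3S)-7-(benzyloxy)-8-methoxychroman-3-yl]-2,3-dimethoxy-1,4-benzoquinone
Product: 18 (3S)-7-(benzyloxy)-8-methoxy-3-(2,3,4,5-tetramethoxyphenyl)chroman, via hydroquinone 17 (not isolated)
Conditions: Na2S2O4, THF/H2O, rt; then Me2SO4, aq. NaOH, n-Bu4NBr (cat.), Ar, rt
Reagents that add atoms: dimethyl sulfate COS(=O)(=O)OC
Why: Dithionite reduces the quinone to the hydroquinone, which is methylated twice in the same flask under argon (Williamson etherification, the standard conversion of 2,3-dimethoxyquinones into tetramethoxyarenes) before it can reoxidize, and neither the benzyl ether nor C3 is affected.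

Step 12
Reactants: 18 (3S)-7-(benzyloxy)-8-methoxy-3-(2,3,4,5-tetramethoxyphenyl)chroman
Product: 19 (3S)-8-methoxy-3-(2,3,4,5-tetramethoxyphenyl)chroman-7-ol
Conditions: H2 (1 atm), 10% Pd/C, EtOAc/MeOH, rt
Reagents that add atoms: none
Why: Catalytic hydrogenolysis cleaves only the benzylic C–O bond of the benzyl ether, since the chroman O1–C2 bond and the methyl ethers are not benzylic, and frees the 7-OH of the target.

**Compound list**

1 | 2-methoxyresorcinol (2-methoxybenzene-1,3-diol) | COc1c(O)cccc1O | starting material
2 | N-[(2,4-dihydroxy-3-methoxyphenyl)methylidene]-N-methylmethanaminium chloride (formed in situ) | C[N+](C)=Cc1ccc(O)c(OC)c1O.[Cl-] | intermediate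
3 | 2,4-dihydroxy-3-methoxybenzaldehyde | COc1c(O)ccc(C=O)c1O | intermediate
4 | 4-(benzyloxy)-2-hydroxy-3-methoxybenzaldehyde | COc1c(OCc2ccccc2)ccc(C=O)c1O | intermediate
5 | acrolein (prop-2-enal) | C=CC=O | starting material
6 | 7-(benzyloxy)-8-methoxy-2H-chromene-3-carbaldehyde | O=CC1=Cc2ccc(OCc3ccccc3)c(OC)c2OC1 | intermediate
7 | 7-(benzyloxy)-8-methoxy-2H-chromene-3-carboxylic acid | OC(=O)C1=Cc2ccc(OCc3ccccc3)c(OC)c2OC1 | intermediate
8 | (3R)-7-(benzyloxy)-8-methoxychroman-3-carboxylic acid | OC(=O)[C@H]1COc2c(ccc(OCc3ccccc3)c2OC)C1 | intermediate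
9 | [(3S)-7-(benzyloxy)-8-methoxychroman-3-yl]methanol | OC[C@H]1COc2c(ccc(OCc3ccccc3)c2OC)C1 | intermediate
10 | (3R)-7-(benzyloxy)-8-methoxychroman-3-carbaldehyde | O=C[C@H]1COc2c(ccc(OCc3ccccc3)c2OC)C1 | intermediate
11 | (3S)-7-(benzyloxy)-3-(2,2-dibromoethenyl)-8-methoxychroman | BrC(Br)=C[C@H]1COc2c(ccc(OCc3ccccc3)c2OC)C1 | intermediate
12 | dimethyl squarate (3,4-dimethoxycyclobut-3-ene-1,2-dione) | COC1=C(OC)C(=O)C1=O | starting material
13 | lithium {[(3S)-7-(benzyloxy)-8-methoxychroman-3-yl]ethynide} (formed in situ) | [Li]C#C[C@H]1COc2c(ccc(OCc3ccccc3)c2OC)C1 | intermediate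
14 | 4-{[(3S)-7-(benzyloxy)-8-methoxychroman-3-yl]ethynyl}-4-hydroxy-2,3-dimethoxycyclobut-2-en-1-one (both carbinol epimers) | COC1=C(OC)C(O)(C#C[C@H]2COc3c(ccc(OCc4ccccc4)c3OC)C2)C1=O | intermediate
15 | (3Z)-6-[(3S)-7-(benzyloxy)-8-methoxychroman-3-yl]-4-hydroxy-2,3-dimethoxyhexa-1,3-dien-5-yn-1-one (formed in situ) | O=C=C(OC)/C(OC)=C(O)\C#C[C@H]1COc2c(ccc(OCc3ccccc3)c2OC)C1 | intermediate
16 | 5-[(3S)-7-(benzyloxy)-8-methoxychroman-3-yl]-2,3-dimethoxy-1,4-benzoquinone | COC1=C(OC)C(=O)C([C@H]2COc3c(ccc(OCc4ccccc4)c3OC)C2)=CC1=O | intermediate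
17 | 2-[(3S)-7-(benzyloxy)-8-methoxychroman-3-yl]-5,6-dimethoxybenzene-1,4-diol (formed in situ) | COc1c(O)cc([C@H]2COc3c(ccc(OCc4ccccc4)c3OC)C2)c(O)c1OC | intermediate
18 | (3S)-7-(benzyloxy)-8-methoxy-3-(2,3,4,5-tetramethoxyphenyl)chroman | COc1cc([C@H]2COc3c(ccc(OCc4ccccc4)c3OC)C2)c(OC)c(OC)c1OC | intermediate
19 | (3S)-8-methoxy-3-(2,3,4,5-tetramethoxyphenyl)chroman-7-ol | COc1cc([C@H]2COc3c(ccc(O)c3OC)C2)c(OC)c(OC)c1OC | target

**Step count**

Total: 12 steps. Longest linear sequence: 12 steps, from 1 to 19; compounds 5 and 12 are purchased and enter in steps 3 and 9.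

**Steps most likely to fail, with fallbacks**

Step 10. The diradical stage may be diverted, either by five-membered closure to an alkylidenecyclopentenedione or by interception of the ring radical through hydrogen abstraction from C2 or C4 of the chroman. The ring expansion would then be run in its closed-shell alkenyl form. Setting out from aldehyde 10, Takai olefination (CHI3, CrCl2, THF, 0 °C) should give the vinyl iodide (3S)-7-(benzyloxy)-3-[(E)-2-iodoethenyl]-8-methoxychroman F1. Iodine–lithium exchange (t-BuLi, Et2O, −78 °C) and addition to 12 should give 4-{(E)-2-[(3S)-7-(benzyloxy)-8-methoxychroman-3-yl]ethenyl}-4-hydroxy-2,3-dimethoxycyclobut-2-en-1-one F2. On heating in toluene (110 °C) this should open to a dienylketene, close ring B by a six-electron electrocyclization with no radical stage, and tautomerize. The fallback returns to the route at hydroquinone 17, which is methylated under the second-stage conditions of step 11.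

Step 8. Configuration at C3 may be lost in the aldehyde, by enolization or by reversible elimination and re-addition of the ring phenoxide, before the olefination is complete. The alkene of ring C would then be kept until the end so that no stereogenic aldehyde is ever made. Setting out from enal 6, Takai olefination (CHI3, CrCl2, THF, 0 °C) should give 7-(benzyloxy)-3-[(E)-2-iodoethenyl]-8-methoxy-2H-chromene F3. Iodine–lithium exchange (t-BuLi, Et2O, −78 °C) and addition to 12 should give 4-{(E)-2-[7-(benzyloxy)-8-methoxy-2H-chromen-3-yl]ethenyl}-4-hydroxy-2,3-dimethoxycyclobut-2-en-1-one F4. Thermolysis in toluene (ring opening, six-electron electrocyclization, tautomerization) should give 2-[7-(benzyloxy)-8-methoxy-2H-chromen-3-yl]-5,6-dimethoxybenzene-1,4-diol F5. Methylation (Me2SO4, K2CO3, acetone, reflux, Ar) should give the isoflav-3-ene 7-(benzyloxy)-8-methoxy-3-(2,3,4,5-tetramethoxyphenyl)-2H-chromene F6. Asymmetric hydrogenation of this 3-aryl-2H-chromene ([Ir(cod)(tBu-PHOX)]BArF with the ligand antipode that gives the 3S product, H2, CH2Cl2), a known reaction class, returns to the route at 18.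

Step 5. Facial selectivity in the hydrogenation of this dialkoxy-substituted acid may be insufficient. Separation of enantiomers would then replace catalyst control. Setting out from 7, hydrogenation with the achiral complex [Ir(cod)(PCy3)(py)]PF6 (H2, CH2Cl2) should give rac-7-(benzyloxy)-8-methoxychroman-3-carboxylic acid F7. Its salt with one enantiomer of 1-phenylethylamine, 1-phenylethylammonium (3R)-7-(benzyloxy)-8-methoxychroman-3-carboxylate F8, would be crystallized to diastereomeric purity; whichever amine antipode delivers the (3R)-acid as the less soluble salt is used. Acidification (aq. HCl) returns to the route at 8.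

**Further compounds**

F1 | step 10 | (3S)-7-(benzyloxy)-3-[(E)-2-iodoethenyl]-8-methoxychroman | I/C=C/[C@H]1COc2c(ccc(OCc3ccccc3)c2OC)C1
F2 | step 10 | 4-{(E)-2-[(3S)-7-(benzyloxy)-8-methoxychroman-3-yl]ethenyl}-4-hydroxy-2,3-dimethoxycyclobut-2-en-1-one | COC1=C(OC)C(O)(/C=C/[C@H]2COc3c(ccc(OCc4ccccc4)c3OC)C2)C1=O
F3 | step 8 | 7-(benzyloxy)-3-[(E)-2-iodoethenyl]-8-methoxy-2H-chromene | I/C=C/C1=Cc2ccc(OCc3ccccc3)c(OC)c2OC1
F4 | step 8 | 4-{(E)-2-[7-(benzyloxy)-8-methoxy-2H-chromen-3-yl]ethenyl}-4-hydroxy-2,3-dimethoxycyclobut-2-en-1-one | COC1=C(OC)C(O)(/C=C/C2=Cc3ccc(OCc4ccccc4)c(OC)c3OC2)C1=O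
F5 | step 8 | 2-[7-(benzyloxy)-8-methoxy-2H-chromen-3-yl]-5,6-dimethoxybenzene-1,4-diol | COc1c(O)cc(C2=Cc3ccc(OCc4ccccc4)c(OC)c3OC2)c(O)c1OC
F6 | step 8 | 7-(benzyloxy)-8-methoxy-3-(2,3,4,5-tetramethoxyphenyl)-2H-chromene | COc1cc(C2=Cc3ccc(OCc4ccccc4)c(OC)c3OC2)c(OC)c(OC)c1OC
F7 | step 5 | rac-7-(benzyloxy)-8-methoxychroman-3-carboxylic acid | OC(=O)C1COc2c(ccc(OCc3ccccc3)c2OC)C1
F8 | step 5 | 1-phenylethylammonium (3R)-7-(benzyloxy)-8-methoxychroman-3-carboxylate (single diastereomer; configuration of the amine not encoded in the SMILES) | CC([NH3+])c1ccccc1.[O-]C(=O)[C@H]1COc2c(ccc(OCc3ccccc3)c2OC)C1
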